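**Plan**

1. Retrosynthesis: the upper pyran ring is cut at O1–C2 and C3–C4 together, with C2 taken to the lactol level. This gives o-hydroxybenzhydrol 20 and arylacetaldehyde 17. Compound 20 is cut at the carbinol–aryl bond into aryl bromide 12 and salicylaldehyde 18, and 12 goes back through isoflavone 7 to acid 4 and resorcinol.
2. Forward order: lower chromone ring (step 3), lower chroman with C3 set (step 4), upper A ring attached (step 9), upper pyran ring closed last (step 10), helpers removed (steps 11 and 12).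
3. Enabling feature: upper C4 is doubly benzylic and bonded to C4a, which is ortho to the O1-bearing carbon C8a and para to the 7-oxygen. C8a(O1)–C4a–C4 is therefore a latent o-quinone methide, and C2–C3 with its dimethoxyphenyl ring is a latent arylacetaldehyde enamine.
4. Stereochemistry: lower C3 (R) comes from Ru/(R,R)-TsDPEN transfer hydrogenation with dynamic kinetic resolution. Upper C3 (R) and C4 (S) are both set in step 10 by the (R)-prolinol catalyst, trans to each other.
5. Temporary groups: the C2 lactol hydroxyl (removed by ionic hydrogenation) and four benzyl ethers (removed by hydrogenolysis).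

Key step: step 10

Remark: (2-bromo-3-methoxyphenyl)acetic acid (1) is taken as a purchasable building block, and the enantiomer of each chiral catalyst is chosen from the accepted transition-state models.

**Route**

Step 1
Reactants: 1 (2-bromo-3-methoxyphenyl)acetic acid
Product: 2 methyl (2-bromo-3-methoxyphenyl)acetate
Conditions: MeOH, H2SO4 (cat.), reflux
Reagents that add atoms: methanol, CO
Why: Fischer esterification masks the acidic proton, which would otherwise consume the boron reagent and deactivate the iridium catalyst of step 2.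

Step 2
Reactants: 2 methyl (2-bromo-3-methoxyphenyl)acetate
Product: 4 (2-bromo-5-hydroxy-3-methoxyphenyl)acetic acid, via aryl boronate 3 (not isolated)
Conditions: [Ir(OMe)(cod)]2 (1.5 mol%), dtbpy (3 mol%), B2pin2, THF, 80 °C; then aq. NaOH, H2O2, 0 °C → rt; then HCl
Reagents that add atoms: bis(pinacolato)diboron, CC1(C)OB(OC1(C)C)B1OC(C)(C)C(C)(C)O1 (boron group of 3); hydrogen peroxide, OO; sodium hydroxide, [Na+].[OH-]
Why: Iridium-catalysed aromatic C–H borylation is sterically governed and tolerates aryl bromides, so only C5, the one ring C–H without an ortho substituent, should be borylated; basic peroxide then converts C–B into C–OH at the same carbon and saponifies the ester (one-pot borylation/oxidation).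

Step 3
Reactants: 4 (2-bromo-5-hydroxy-3-methoxyphenyl)acetic acid; 5 resorcinol
Product: 7 3-(2-bromo-5-hydroxy-3-methoxyphenyl)-7-hydroxy-4H-chromen-4-one, via deoxybenzoin 6 (not isolated)
Conditions: BF3·OEt2, 85 °C; then DMF, MsCl, 60 °C; H2O
Reagents that add atoms: N,N-dimethylformamide, CN(C)C=O
Why: BF3-promoted Friedel–Crafts acylation of resorcinol at C4 should give the 2,4-dihydroxydeoxybenzoin, whose methylene is formylated by the DMF/MsCl iminium reagent and closed through the ortho hydroxyl to the chromone (deoxybenzoin route to isoflavones).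

Step 4
Reactants: 7 3-(2-bromo-5-hydroxy-3-methoxyphenyl)-7-hydroxy-4H-chromen-4-one
Product: 11 (R)-3-(2-bromo-5-hydroxy-3-methoxyphenyl)chroman-7-ol, via isoflavanone 8 (not isolated), via cis-isoflavan-4-ol 9 (not isolated), via p-quinone methide 10 (not isolated)
Conditions: RuCl[(R,R)-TsDPEN](p-cymene) (3 mol%), HCO2H/Et3N (5:2), EtOAc, 45 °C
Reagents that add atoms: none
Why: Noyori-type asymmetric transfer hydrogenation first reduces the chromone C2=C3 bond to the configurationally labile isoflavanone, then reduces one ketone enantiomer faster (dynamic kinetic resolution) to the cis-(3R,4R) alcohol, and the free 7-hydroxyl finally expels the benzylic hydroxyl as a p-quinone methide that is reduced in turn, so C3 (R) is set by the (R,R) catalyst and C4 becomes CH2.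

Step 5
Reactants: 11 (R)-3-(2-bromo-5-hydroxy-3-methoxyphenyl)chroman-7-ol
Product: 12 (R)-7-(benzyloxy)-3-[5-(benzyloxy)-2-bromo-3-methoxyphenyl]chromane
Conditions: BnBr (2.4 equiv), K2CO3, DMF, rt
Reagents that add atoms: benzyl bromide, BrCc1ccccc1
Why: Williamson ether synthesis protects both phenols as benzyl ethers, which withstand the organolithium, acid and Lewis acid steps ahead and do not affect C3.

Step 6
Reactants: 13 2,6-dimethoxyphenol
Product: 14 2-(benzyloxy)-1,3-dimethoxybenzene
Conditions: BnBr, K2CO3, acetone, reflux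
Reagents that add atoms: benzyl bromide, BrCc1ccccc1
Why: Williamson ether synthesis on the only phenol present.

Step 7
Reactants: 14 2-(benzyloxy)-1,3-dimethoxybenzene
Product: 15 3-(benzyloxy)-2,4-dimethoxybenzaldehyde
Conditions: POCl3, DMF, 80 °C; then ice-water
Reagents that add atoms: N,N-dimethylformamide, CN(C)C=O; water, O
Why: Vilsmeier–Haack formylation should occur at C4, which is para to one methoxy group and ortho to the other, whereas C5 is activated only by the flanked, twisted benzyloxy group.

Step 8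
Reactants: 15 3-(benzyloxy)-2,4-dimethoxybenzaldehyde
Product: 17 2-[3-(benzyloxy)-2,4-dimethoxyphenyl]acetaldehyde, via enol ether 16 (not isolated)
Conditions: MeOCH2PPh3Cl, KOtBu, THF, 0 °C → rt; then 2 M HCl, THF, 45 °C
Reagents that add atoms: (methoxymethyl)triphenylphosphonium chloride, COC[P+](c1ccccc1)(c1ccccc1)c1ccccc1.[Cl-]; water, O
Why: Wittig methoxymethylenation followed by acid hydrolysis of the enol ether is the standard one-carbon homologation of an aryl aldehyde to the arylacetaldehyde.

Step 9
Reactants: 12 (R)-7-(benzyloxy)-3-[5-(benzyloxy)-2-bromo-3-methoxyphenyl]chromane; 18 4-(benzyloxy)-2-hydroxybenzaldehyde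
Product: 20 [4-(benzyloxy)-2-hydroxyphenyl]{4-(benzyloxy)-2-[(3R)-7-(benzyloxy)chroman-3-yl]-6-methoxyphenyl}methanol as a mixture of carbinol epimers, via aryllithium 19 (not isolated)
Conditions: t-BuLi (2.1 equiv), THF, −78 °C; then 18 pre-treated with NaH (THF), −78 → 0 °C; aq. NH4Cl
Reagents that add atoms: tert-butyllithium, [Li]C(C)(C)C (lithium of 19)
Why: Bromine–lithium exchange at −78 °C is faster than any deprotonation, and the methoxy-stabilised aryllithium should add 1,2 to the aldehyde of the preformed sodium phenoxide; the carbinol configuration is irrelevant because this carbon becomes sp2 in step 10, and the acid-labile product is taken on without chromatography on acidic silica.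

Step 10
Reactants: 20 o-hydroxybenzhydrol (as above); 17 2-[3-(benzyloxy)-2,4-dimethoxyphenyl]acetaldehyde
Product: 22 (3R,4S)-7-(benzyloxy)-4-{4-(benzyloxy)-2-[(3R)-7-(benzyloxy)chroman-3-yl]-6-methoxyphenyl}-3-[3-(benzyloxy)-2,4-dimethoxyphenyl]chroman-2-ol as both C2 epimers, via o-quinone methide 21 (not isolated)
Conditions: (R)-α,α-diphenylprolinol trimethylsilyl ether (20 mol%), PhCO2H (20 mol%), CHCl3, 0 °C → rt, slow addition of 17
Reagents that add atoms: none
Why: Benzoic acid ionises the doubly benzylic, oxygen-stabilised carbinol of 20 to the (E)-o-quinone methide 21 (O1=C8a–C4a=C4), while the catalyst turns 17 into an (E)-enamine whose α-carbon (future C3) adds to C4 past the small methoxy flank of the twisted aryl ring, after which the released phenoxide O1 closes onto the iminium carbon (future C2) and hydrolysis of the N,O-acetal gives lactol 22 and returns the catalyst. The closest known reaction type is the secondary-amine-catalysed Michael addition–hemiacetalisation of aldehydes with o-quinone methides generated in situ from o-hydroxybenzhydrols, a formal inverse-electron-demand oxa-[4+2] annulation. The pyran ring is closed as a stepwise [4+2] annulation, first the C3–C4 bond by intermolecular conjugate addition and then the O1–C2 bond by 6-exo-trig addition of the phenoxide to the iminium ion. C3 is set by the catalyst, whose diphenyl(silyloxy)methyl group blocks one face of the enamine, so the (R)-catalyst is expected to deliver 3R. C4 is set in the same bond-forming event by the synclinal, endo-like approach of the E-enamine to the E-quinone methide, which places the two aryl groups trans (4S), the arrangement that is also the more stable one. The step needs regioselective attack of the enamine carbon at C4 (given by the polarisation of the oxadiene), catalyst-controlled face selectivity that overrides the remote lower stereocentre, and suppression of aldehyde self-condensation, which the stabilised, persistent quinone methide and the slow addition of 17 should secure.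

Step 11
Reactants: 22 lactol (as above)
Product: 23 (3R,4S)-7-(benzyloxy)-4-{4-(benzyloxy)-2-[(3R)-7-(benzyloxy)chroman-3-yl]-6-methoxyphenyl}-3-[3-(benzyloxy)-2,4-dimethoxyphenyl]chromane
Conditions: Et3SiH, BF3·OEt2, CH2Cl2, −78 → −30 °C
Reagents that add atoms: none
Why: Ionic hydrogenation of the lactol through the cyclic aryloxocarbenium ion replaces the anomeric hydroxyl by hydrogen at low temperature without involving C3 or C4.

Step 12
Reactants: 23 tetrabenzyl ether (as above)
Product: 24 (3R,4S)-4-{4-hydroxy-2-[(3R)-7-hydroxychroman-3-yl]-6-methoxyphenyl}-3-(3-hydroxy-2,4-dimethoxyphenyl)chroman-7-ol (CNP0305801.1)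
Conditions: H2 (1 atm), 10% Pd/C, EtOAc/MeOH, rt
Reagents that add atoms: none
Why: Catalytic hydrogenolysis should cleave the four benzyl ethers and leave the methyl ethers, the chroman C–O bonds and the three stereocentres untouched.

**Compound list**

1 | (2-bromo-3-methoxyphenyl)acetic acid | COc1cccc(CC(=O)O)c1Br | starting material
2 | methyl (2-bromo-3-methoxyphenyl)acetate | COC(=O)Cc1cccc(OC)c1Br | intermediate
3 | methyl [2-bromo-3-methoxy-5-(4,4,5,5-tetramethyl-1,3,2-dioxaborolan-2-yl)phenyl]acetate | COC(=O)Cc1cc(B2OC(C)(C)C(C)(C)O2)cc(OC)c1Br | intermediate (not isolated)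
4 | (2-bromo-5-hydroxy-3-methoxyphenyl)acetic acid | COc1cc(O)cc(CC(=O)O)c1Br | intermediate
5 | resorcinol (benzene-1,3-diol) | Oc1cccc(O)c1 | starting material
6 | 2-(2-bromo-5-hydroxy-3-methoxyphenyl)-1-(2,4-dihydroxyphenyl)ethan-1-one | COc1cc(O)cc(CC(=O)c2ccc(O)cc2O)c1Br | intermediate (not isolated)
7 | 3-(2-bromo-5-hydroxy-3-methoxyphenyl)-7-hydroxy-4H-chromen-4-one | COc1cc(O)cc(-c2coc3cc(O)ccc3c2=O)c1Br | intermediate
8 | rac-3-(2-bromo-5-hydroxy-3-methoxyphenyl)-7-hydroxychroman-4-one (C3 epimerising) | COc1cc(O)cc(C2COc3cc(O)ccc3C2=O)c1Br | intermediate (not isolated)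
9 | (3R,4R)-3-(2-bromo-5-hydroxy-3-methoxyphenyl)chromane-4,7-diol (cis) | COc1cc(O)cc([C@@H]2COc3cc(O)ccc3[C@@H]2O)c1Br | intermediate (not isolated)
10 | (R)-3-(2-bromo-5-hydroxy-3-methoxyphenyl)-2H-chromen-7(3H)-one (p-quinone methide) | COc1cc(O)cc([C@@H]2COC3=CC(=O)C=CC3=C2)c1Br | intermediate (not isolated)
11 | (R)-3-(2-bromo-5-hydroxy-3-methoxyphenyl)chroman-7-ol | COc1cc(O)cc([C@@H]2COc3cc(O)ccc3C2)c1Br | intermediate
12 | (R)-7-(benzyloxy)-3-[5-(benzyloxy)-2-bromo-3-methoxyphenyl]chromane | COc1cc(OCc2ccccc2)cc([C@@H]2COc3cc(OCc4ccccc4)ccc3C2)c1Br | intermediate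
13 | 2,6-dimethoxyphenol | COc1cccc(OC)c1O | starting material
14 | 2-(benzyloxy)-1,3-dimethoxybenzene | COc1cccc(OC)c1OCc1ccccc1 | intermediate
15 | 3-(benzyloxy)-2,4-dimethoxybenzaldehyde | O=Cc1ccc(OC)c(OCc2ccccc2)c1OC | intermediate
16 | 2-(benzyloxy)-1,3-dimethoxy-4-(2-methoxyethenyl)benzene (E/Z mixture) | COC=Cc1ccc(OC)c(OCc2ccccc2)c1OC | intermediate (not isolated)
17 | 2-[3-(benzyloxy)-2,4-dimethoxyphenyl]acetaldehyde | O=CCc1ccc(OC)c(OCc2ccccc2)c1OC | intermediate
18 | 4-(benzyloxy)-2-hydroxybenzaldehyde | O=Cc1ccc(OCc2ccccc2)cc1O | starting material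
19 | {4-(benzyloxy)-2-[(3R)-7-(benzyloxy)chroman-3-yl]-6-methoxyphenyl}lithium | COc1cc(OCc2ccccc2)cc([C@@H]2COc3cc(OCc4ccccc4)ccc3C2)c1[Li] | intermediate (not isolated)
20 | [4-(benzyloxy)-2-hydroxyphenyl]{4-(benzyloxy)-2-[(3R)-7-(benzyloxy)chroman-3-yl]-6-methoxyphenyl}methanol (carbinol epimers) | COc1cc(OCc2ccccc2)cc([C@@H]2COc3cc(OCc4ccccc4)ccc3C2)c1C(O)c1ccc(OCc2ccccc2)cc1O | intermediate
21 | (6E)-3-(benzyloxy)-6-({4-(benzyloxy)-2-[(3R)-7-(benzyloxy)chroman-3-yl]-6-methoxyphenyl}methylidene)cyclohexa-2,4-dien-1-one (o-quinone methide) | COc1cc(OCc2ccccc2)cc([C@@H]2COc3cc(OCc4ccccc4)ccc3C2)c1/C=C1\C=CC(OCc2ccccc2)=CC1=O | intermediate (not isolated)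
22 | (3R,4S)-7-(benzyloxy)-4-{4-(benzyloxy)-2-[(3R)-7-(benzyloxy)chroman-3-yl]-6-methoxyphenyl}-3-[3-(benzyloxy)-2,4-dimethoxyphenyl]chroman-2-ol (C2 epimers) | COc1ccc([C@@H]2C(O)Oc3cc(OCc4ccccc4)ccc3[C@H]2c2c(OC)cc(OCc3ccccc3)cc2[C@@H]2COc3cc(OCc4ccccc4)ccc3C2)c(OC)c1OCc1ccccc1 | intermediate
23 | (3R,4S)-7-(benzyloxy)-4-{4-(benzyloxy)-2-[(3R)-7-(benzyloxy)chroman-3-yl]-6-methoxyphenyl}-3-[3-(benzyloxy)-2,4-dimethoxyphenyl]chromane | COc1ccc([C@@H]2COc3cc(OCc4ccccc4)ccc3[C@H]2c2c(OC)cc(OCc3ccccc3)cc2[C@@H]2COc3cc(OCc4ccccc4)ccc3C2)c(OC)c1OCc1ccccc1 | intermediate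
24 | (3R,4S)-4-{4-hydroxy-2-[(3R)-7-hydroxychroman-3-yl]-6-methoxyphenyl}-3-(3-hydroxy-2,4-dimethoxyphenyl)chroman-7-ol | COc1ccc([C@@H]2COc3cc(O)ccc3[C@H]2c2c(OC)cc(O)cc2[C@@H]2COc3cc(O)ccc3C2)c(OC)c1O | target

**Step count and risks**

Total steps: 12. Longest linear sequence: 9 (steps 1–5 and 9–12).

Step 10. The bulky enamine may fail to reach the methide carbon, which is flanked by the 2,6-disubstituted aryl ring, so that the quinone methide oligomerises and the aldehyde self-condenses; the face selectivity may also be eroded. The fallback sets out from 20 and the enol ether 16, isolated as its E isomer after the Wittig stage of step 8. Warming the two with catalytic PPTS and 4 Å molecular sieves in toluene at 50 °C generates 21, which the small enol ether intercepts in an uncatalysed inverse-electron-demand oxa-Diels–Alder reaction through the endo transition state. This should give the two trans-diaryl cyclic acetals, (2S,3R,4S)-7-(benzyloxy)-4-{4-(benzyloxy)-2-[(3R)-7-(benzyloxy)chroman-3-yl]-6-methoxyphenyl}-3-[3-(benzyloxy)-2,4-dimethoxyphenyl]-2-methoxychromane F1 and its (2R,3S,4R) isomer F2. They are diastereomers because of the lower stereocentre and are separated by chromatography. Ionic hydrogenation of F1 (Et3SiH, BF3·OEt2, CH2Cl2, −78 °C) comes back to the route at 23.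

Step 4. The cascade may stall, either at the conjugate reduction of the phenolic chromone or at the isoflavan-4-ol when the quinone methide does not form. The fallback sets out from 7. Benzylation of both phenols (BnBr, K2CO3, DMF) gives 7-(benzyloxy)-3-[5-(benzyloxy)-2-bromo-3-methoxyphenyl]-4H-chromen-4-one F3. Transfer hydrogenation with the same ruthenium catalyst then stops at (3R,4R)-7-(benzyloxy)-3-[5-(benzyloxy)-2-bromo-3-methoxyphenyl]chroman-4-ol F4, which is isolated. Its hydroxyl is removed in a separate ionic hydrogenation through the p-alkoxybenzylic cation (Et3SiH, TFA, CH2Cl2, 0 °C), which comes back to the route at 12.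

Step 11. The Lewis acid may ionise the C3–C4 bond (retro-Michael loss of the stabilised quinone methide) or the doubly benzylic C4 instead of the anomeric centre, which would scramble the new stereocentres. The fallback sets out from 22. NaBH4 in MeOH/THF at 0 °C reduces the open hydroxy-aldehyde tautomer to (2R,3S)-3-[4-(benzyloxy)-2-hydroxyphenyl]-3-{4-(benzyloxy)-2-[(3R)-7-(benzyloxy)chroman-3-yl]-6-methoxyphenyl}-2-[3-(benzyloxy)-2,4-dimethoxyphenyl]propan-1-ol F5. Mitsunobu etherification (PPh3, DIAD, THF, 0 °C) then recloses the pyran ring by 6-exo-tet displacement at the primary carbon without touching C3 or C4, and comes back to the route at 23.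

**Further compounds**

F1 | step 10 | (2S,3R,4S)-7-(benzyloxy)-4-{4-(benzyloxy)-2-[(3R)-7-(benzyloxy)chroman-3-yl]-6-methoxyphenyl}-3-[3-(benzyloxy)-2,4-dimethoxyphenyl]-2-methoxychromane | COc1ccc([C@@H]2[C@@H](OC)Oc3cc(OCc4ccccc4)ccc3[C@H]2c2c(OC)cc(OCc3ccccc3)cc2[C@@H]2COc3cc(OCc4ccccc4)ccc3C2)c(OC)c1OCc1ccccc1
F2 | step 10 | (2R,3S,4R)-7-(benzyloxy)-4-{4-(benzyloxy)-2-[(3R)-7-(benzyloxy)chroman-3-yl]-6-methoxyphenyl}-3-[3-(benzyloxy)-2,4-dimethoxyphenyl]-2-methoxychromane | COc1ccc([C@H]2[C@H](OC)Oc3cc(OCc4ccccc4)ccc3[C@@H]2c2c(OC)cc(OCc3ccccc3)cc2[C@@H]2COc3cc(OCc4ccccc4)ccc3C2)c(OC)c1OCc1ccccc1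
F3 | step 4 | 7-(benzyloxy)-3-[5-(benzyloxy)-2-bromo-3-methoxyphenyl]-4H-chromen-4-one | COc1cc(OCc2ccccc2)cc(-c2coc3cc(OCc4ccccc4)ccc3c2=O)c1Br
F4 | step 4 | (3R,4R)-7-(benzyloxy)-3-[5-(benzyloxy)-2-bromo-3-methoxyphenyl]chroman-4-ol | COc1cc(OCc2ccccc2)cc([C@@H]2COc3cc(OCc4ccccc4)ccc3[C@@H]2O)c1Br
F5 | step 11 | (2R,3S)-3-[4-(benzyloxy)-2-hydroxyphenyl]-3-{4-(benzyloxy)-2-[(3R)-7-(benzyloxy)chroman-3-yl]-6-methoxyphenyl}-2-[3-(benzyloxy)-2,4-dimethoxyphenyl]propan-1-ol | COc1ccc([C@H](CO)[C@@H](c2ccc(OCc3ccccc3)cc2O)c2c(OC)cc(OCc3ccccc3)cc2[C@@H]2COc3cc(OCc4ccccc4)ccc3C2)c(OC)c1OCc1ccccc1
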